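**Assumption:** the target is all-E halocynthiaxanthin. Ring A and plain locants (C1–C15) mean the acetylenic half; ring B and primed locants (C1'–C15') mean the epoxy ketone half.

## Retrosynthetic overview

1. Last bond C12'–C13': Stille coupling of pentaenynyl iodide 20 (ring A half plus the central C8 unit) with dienone stannane 33 (ring B half), then removal of two silyl ethers.
2. 33: the C8'–C9' bond and the 9'E alkene come from a nickel-catalysed aldehyde C–H addition (hydroacylation) of β,γ-epoxy aldehyde 28 to stannyl enyne 32.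
3. 20: Stille coupling of dienyl stannane 14 with the symmetric C8 diiodide 19 (from (E)-1,2-dichloroethene and propyne); 14 comes from Sonogashira coupling of enol triflate 10 with enynol 11.
4. Ring order: the one carbocycle is built first (steps 1–5, C3 set by transfer hydrogenation) and serves both rings through triflate 10; the epoxide ring of ring B is closed later (step 14, Sharpless epoxidation).

## Route

Step 1
Reactants: 1 mesityl oxide (4-methylpent-3-en-2-one); 2 methyl acetoacetate
Product: 5 isophorone (3,5,5-trimethylcyclohex-2-en-1-one), via keto ester 3 (not isolated), via keto acid 4 (not isolated)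
Conditions: NaOMe (0.2 equiv), MeOH, reflux; then 20% aq H2SO4, reflux
Reagents that add atoms: none
Why: Base-catalysed Michael addition followed by intramolecular aldol condensation (Robinson-type annulation) closes the ring, and acid hydrolysis with decarboxylation of the vinylogous β-keto acid leaves isophorone with no stereocentre.

Step 2
Reactants: 5 isophorone
Product: 6 ketoisophorone (2,6,6-trimethylcyclohex-2-ene-1,4-dione)
Conditions: tBuOOH (5 equiv), Pd(OH)2/C (5 mol%), K2CO3 (0.25 equiv), CH2Cl2, 4→24 °C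
Reagents that add atoms: tert-butyl hydroperoxide, CC(C)(C)OO
Why: Catalytic allylic (γ) C–H oxidation of the enone turns the ring CH2 beside the gem-dimethyl carbon into the second carbonyl, giving the ene-dione.

Step 3
Reactants: 6 ketoisophorone
Product: 7 (4S)-4-hydroxy-2,6,6-trimethylcyclohex-2-en-1-one
Conditions: RuCl[(S,S)-TsDPEN](p-cymene) (0.5 mol%), iPrOH, 25 °C
Reagents that add atoms: none
Why: Noyori asymmetric transfer hydrogenation reduces only the less hindered C4 carbonyl, and the (S,S) catalyst, reading the alkene as the π group, gives the 4S alcohol that becomes C3 of ring A and C3' of ring B.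

Step 4
Reactants: 7 (4S)-4-hydroxy-2,6,6-trimethylcyclohex-2-en-1-one
Product: 8 (4S)-2,6,6-trimethyl-4-(triethylsilyloxy)cyclohex-2-en-1-one
Conditions: Et3SiCl, imidazole, CH2Cl2, 0 °C
Reagents that add atoms: chlorotriethylsilane, CC[Si](Cl)(CC)CC
Why: Standard silyl ether formation protects the only hydroxyl with a group that can be removed at the end under buffered fluoride conditions.

Step 5
Reactants: 8 (4S)-2,6,6-trimethyl-4-(triethylsilyloxy)cyclohex-2-en-1-one
Product: 10 (4R)-2,6,6-trimethyl-4-(triethylsilyloxy)cyclohex-1-en-1-yl trifluoromethanesulfonate, via lithium enolate 9 (not isolated)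
Conditions: Li[HB(sBu)3], THF, −78 °C; then PhNTf2, DMPU, −78→0 °C
Reagents that add atoms: N-phenylbis(trifluoromethanesulfonimide), FC(F)(F)S(=O)(=O)N(c1ccccc1)S(=O)(=O)C(F)(F)F
Why: Conjugate hydride reduction gives the tetrasubstituted enolate regiospecifically (the other α-carbon is quaternary) and O-triflation traps it (reductive triflation); the carbinol centre is untouched and only changes descriptor.

Step 6
Reactants: 10 enol triflate; 11 (E)-3-methylpent-2-en-4-yn-1-ol
Product: 12 (2E)-3-methyl-5-[(4R)-2,6,6-trimethyl-4-(triethylsilyloxy)cyclohex-1-en-1-yl]pent-2-en-4-yn-1-ol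
Conditions: Pd(PPh3)4 (5 mol%), CuI (10 mol%), iPr2NH, DMF, 25→50 °C
Reagents that add atoms: none
Why: Sonogashira coupling of the hindered enol triflate with the terminal alkyne forms C6–C7 and carries the preset 9E alkene unchanged.

Step 7
Reactants: 12 enynol
Product: 13 (2E)-3-methyl-5-[(4R)-2,6,6-trimethyl-4-(triethylsilyloxy)cyclohex-1-en-1-yl]pent-2-en-4-ynal
Conditions: MnO2 (20 equiv), CH2Cl2, 25 °C
Reagents that add atoms: none
Why: MnO2 oxidises the allylic alcohol selectively to the enal without touching the alkyne, silyl ether or alkene geometry.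

Step 8
Reactants: 13 enynal
Product: 14 tributyl{(1E,3E)-4-methyl-6-[(4R)-2,6,6-trimethyl-4-(triethylsilyloxy)cyclohex-1-en-1-yl]hexa-1,3-dien-5-yn-1-yl}stannane
Conditions: CrCl2 (8 equiv), Bu3SnCHBr2 (2 equiv), LiI (4 equiv), THF/DMF, 25 °C, dark
Reagents that add atoms: (dibromomethyl)tributylstannane, CCCC[Sn](CCCC)(CCCC)C(Br)Br
Why: The Hodgson stannyl variant of the Takai olefination adds C12 through a gem-dichromium species and gives the E vinylstannane (11E).

Step 9
Reactants: 15 (E)-1,2-dichloroethene; 16 propyne (2.5 equiv)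
Product: 17 (E)-oct-4-ene-2,6-diyne
Conditions: Pd(PPh3)4 (4 mol%), CuI (8 mol%), nBuNH2, THF, 25 °C
Reagents that add atoms: none
Why: Twofold Sonogashira coupling of the trans-dichloroalkene proceeds with retention, so the future C15=C15' bond is E from the start.

Step 10
Reactants: 17 (E)-oct-4-ene-2,6-diyne
Product: 19 (2E,4E,6E)-2,7-diiodoocta-2,4,6-triene, via bis-zirconocene adduct 18 (not isolated)
Conditions: Cp2Zr(H)Cl (2.6 equiv), THF, 25→40 °C; then I2 (2.4 equiv), 0 °C, dark
Reagents that add atoms: iodine, II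
Why: Syn hydrozirconation places zirconium on the less hindered methyl-bearing alkyne carbons (thermodynamic control with slight excess hydride) and iodinolysis goes with retention, so both new trisubstituted alkenes (13E, 13'E) are set.

Step 11
Reactants: 14 dienyl stannane; 19 diiodide (4 equiv, excess recovered)
Product: 20 triethyl{[(1R)-4-[(3E,5E,7E,9E,11E)-12-iodo-3,7-dimethyltrideca-3,5,7,9,11-pentaen-1-yn-1-yl]-3,5,5-trimethylcyclohex-3-en-1-yl]oxy}silane
Conditions: Pd2(dba)3 (2.5 mol%), AsPh3 (20 mol%), NMP, 25 °C, dark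
Reagents that add atoms: none
Why: Stille coupling forms C12–C13 with retention at both partners, and the excess of the symmetric diiodide keeps the second coupling down.

Step 12
Reactants: 10 enol triflate
Product: 21 methyl (4R)-2,6,6-trimethyl-4-(triethylsilyloxy)cyclohex-1-ene-1-carboxylate
Conditions: Pd(OAc)2 (5 mol%), PPh3 (10 mol%), CO (1 atm), Et3N, MeOH/DMF, 60 °C
Reagents that add atoms: carbon monoxide, [C-]#[O+]; methanol, CO
Why: Palladium-catalysed methoxycarbonylation of the enol triflate installs C7' as an ester.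

Step 13
Reactants: 21 ester
Product: 22 [(4R)-2,6,6-trimethyl-4-(triethylsilyloxy)cyclohex-1-en-1-yl]methanol
Conditions: iBu2AlH, CH2Cl2, −78→0 °C
Reagents that add atoms: none
Why: Hydride reduction of the hindered conjugated ester gives the primary allylic alcohol needed for directed epoxidation.

Step 14
Reactants: 22 allylic alcohol
Product: 23 [(1R,4S,6R)-2,2,6-trimethyl-4-(triethylsilyloxy)-7-oxabicyclo[4.1.0]heptan-1-yl]methanol (epoxide anti to the silyloxy group)
Conditions: Ti(OiPr)4 (20 mol%), D-(−)-diethyl tartrate (24 mol%), tBuOOH, 4 Å MS, CH2Cl2, −20 °C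
Reagents that add atoms: tert-butyl hydroperoxide, CC(C)(C)OO
Why: Sharpless asymmetric epoxidation with the D-(−)-tartrate delivers oxygen to the alkene face opposite the silyloxy group under reagent control, setting both epoxide centres (5'R and 6'S of the target) in one step.

Step 15
Reactants: 23 epoxy alcohol
Product: 24 (1S,4S,6R)-2,2,6-trimethyl-4-(triethylsilyloxy)-7-oxabicyclo[4.1.0]heptane-1-carbaldehyde
Conditions: (nPr)4N[RuO4] (5 mol%), NMO, 4 Å MS, CH2Cl2, 25 °C
Reagents that add atoms: none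
Why: Ley–Griffith oxidation gives the non-enolisable epoxy aldehyde without epimerisation or epoxide opening.

Step 16
Reactants: 24 epoxy aldehyde
Product: 25 (1S,4S,6R)-1-ethenyl-2,2,6-trimethyl-4-(triethylsilyloxy)-7-oxabicyclo[4.1.0]heptane
Conditions: Ph3PCH3Br, KN(SiMe3)2, THF, 0→25 °C
Reagents that add atoms: methyltriphenylphosphonium bromide, C[P+](c1ccccc1)(c1ccccc1)c1ccccc1.[Br-]
Why: Wittig methylenation adds C8'; the aldehyde has no α-hydrogen, so the basic ylide cannot open the epoxide.

Step 17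
Reactants: 25 vinyl epoxide
Product: 27 2-[(1S,4S,6R)-2,2,6-trimethyl-4-(triethylsilyloxy)-7-oxabicyclo[4.1.0]heptan-1-yl]ethan-1-ol, via trialkylborane 26 (not isolated)
Conditions: 9-BBN (9-borabicyclo[3.3.1]nonane), THF, 0→25 °C; then NaOH, H2O2, 0 °C
Reagents that add atoms: hydrogen peroxide, OO
Why: Anti-Markovnikov hydroboration–oxidation of the monosubstituted alkene puts oxygen on C8', and the bulky dialkylborane (no free BH3) avoids hydride opening of the vinyl epoxide.

Step 18
Reactants: 27 epoxy alcohol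
Product: 28 2-[(1S,4S,6R)-2,2,6-trimethyl-4-(triethylsilyloxy)-7-oxabicyclo[4.1.0]heptan-1-yl]acetaldehyde
Conditions: Dess–Martin periodinane, pyridine, CH2Cl2, 0 °C; used at once
Reagents that add atoms: none
Why: Dess–Martin oxidation under buffered, base-free conditions gives the β,γ-epoxy aldehyde without the β-elimination that would open the epoxide.

Step 19
Reactants: 29 1,4-dichlorobut-2-yne
Product: 31 penta-1,3-diyne, via sodium butadiynide 30 (not isolated)
Conditions: NaNH2 (3 equiv), liq. NH3, −40 °C; then MeI, −60 °C; distilled into THF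
Reagents that add atoms: iodomethane, CI
Why: Double dehydrochlorination with isomerisation gives the diynide, which is methylated at the anionic carbon (acetylide alkylation).

Step 20
Reactants: 31 penta-1,3-diyne
Product: 32 tributyl[(1E)-pent-1-en-3-yn-1-yl]stannane
Conditions: Bu3SnH (1.0 equiv), PdCl2(PPh3)2 (1 mol%), THF, 0 °C
Reagents that add atoms: tributyltin hydride, CCCC[SnH](CCCC)CCCC
Why: Palladium-catalysed syn hydrostannation of the terminal alkyne puts tin on the terminal carbon and gives the E alkene (11'E); the minor internal regioisomer is removed by chromatography.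

Step 21
Reactants: 28 β,γ-epoxy aldehyde; 32 stannyl enyne (1.5 equiv)
Product: 33 (3E,5E)-3-methyl-6-(tributylstannyl)-1-[(1S,4S,6R)-2,2,6-trimethyl-4-(triethylsilyloxy)-7-oxabicyclo[4.1.0]heptan-1-yl]hexa-3,5-dien-2-one
Conditions: Ni(cod)2 (10 mol%), IPr (1,3-bis(2,6-diisopropylphenyl)imidazol-2-ylidene, 10 mol%, premixed with the nickel), toluene, 40 °C, slow addition of 28
Reagents that add atoms: none
Why: Proposed new method: redox-neutral hydroacylation of a 1,3-enyne by an aldehyde on zerovalent nickel. Alkene-directed oxidative cyclisation of enyne and aldehyde forms the C8'–C9' bond at the methyl-bearing alkyne carbon; β-hydride elimination from the nickel alkoxide makes the ketone; C–H reductive elimination delivers hydrogen syn to the acyl group, which fixes 9'E. The closest known reaction types are the nickel-catalysed reductive coupling of 1,3-enynes with aldehydes (same regiochemistry and syn addition, but needing a borane reductant and giving the alcohol) and the nickel-catalysed hydroacylation of simple alkynes. New here are the enyne partner, the base-sensitive β,γ-epoxy aldehyde and the vinylstannane carried through.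

Step 22
Reactants: 20 pentaenynyl iodide; 33 dienone stannane
Product: 34 3,3'-bis-O-triethylsilyl halocynthiaxanthin (all-E)
Conditions: Pd2(dba)3 (5 mol%), AsPh3 (40 mol%), NMP, 25→40 °C, dark
Reagents that add atoms: none
Why: Stille coupling forms C12'–C13' with retention of both alkene geometries under neutral conditions that the β,γ-epoxy ketone tolerates.

Step 23
Reactants: 34 bis-silyl ether
Product: 35 halocynthiaxanthin (target; all-E; ring A 3R; ring B 3'S,5'R,6'S)
Conditions: HF·pyridine, pyridine, THF, 0 °C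
Reagents that add atoms: none
Why: Buffered fluoride cleaves the two secondary triethylsilyl ethers without base-induced opening of the epoxide or acid damage to the polyene.

## Compound list

1 | mesityl oxide (4-methylpent-3-en-2-one) | CC(=O)C=C(C)C | starting material
2 | methyl acetoacetate | COC(=O)CC(C)=O | starting material
3 | methyl 2,6,6-trimethyl-4-oxocyclohex-2-ene-1-carboxylate (racemic) | COC(=O)C1C(C)=CC(=O)CC1(C)C | intermediate
4 | 2,6,6-trimethyl-4-oxocyclohex-2-ene-1-carboxylic acid (racemic) | OC(=O)C1C(C)=CC(=O)CC1(C)C | intermediate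
5 | isophorone (3,5,5-trimethylcyclohex-2-en-1-one) | CC1=CC(=O)CC(C)(C)C1 | intermediate
6 | ketoisophorone (2,6,6-trimethylcyclohex-2-ene-1,4-dione) | CC1=CC(=O)CC(C)(C)C1=O | intermediate
7 | (4S)-4-hydroxy-2,6,6-trimethylcyclohex-2-en-1-one | O=C1C(C)=C[C@@H](O)CC1(C)C | intermediate
8 | (4S)-2,6,6-trimethyl-4-(triethylsilyloxy)cyclohex-2-en-1-one | O=C1C(C)=C[C@@H](O[Si](CC)(CC)CC)CC1(C)C | intermediate
9 | lithium (4R)-2,6,6-trimethyl-4-(triethylsilyloxy)cyclohex-1-en-1-olate | [Li+].[O-]C1=C(C)C[C@@H](O[Si](CC)(CC)CC)CC1(C)C | intermediate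
10 | (4R)-2,6,6-trimethyl-4-(triethylsilyloxy)cyclohex-1-en-1-yl trifluoromethanesulfonate | CC1=C(OS(=O)(=O)C(F)(F)F)C(C)(C)C[C@H](O[Si](CC)(CC)CC)C1 | intermediate
11 | (E)-3-methylpent-2-en-4-yn-1-ol | C#C/C(C)=C/CO | starting material
12 | (2E)-3-methyl-5-[(4R)-2,6,6-trimethyl-4-(triethylsilyloxy)cyclohex-1-en-1-yl]pent-2-en-4-yn-1-ol | CC1=C(C#C/C(C)=C/CO)C(C)(C)C[C@H](O[Si](CC)(CC)CC)C1 | intermediate
13 | (2E)-3-methyl-5-[(4R)-2,6,6-trimethyl-4-(triethylsilyloxy)cyclohex-1-en-1-yl]pent-2-en-4-ynal | CC1=C(C#C/C(C)=C/C=O)C(C)(C)C[C@H](O[Si](CC)(CC)CC)C1 | intermediate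
14 | tributyl{(1E,3E)-4-methyl-6-[(4R)-2,6,6-trimethyl-4-(triethylsilyloxy)cyclohex-1-en-1-yl]hexa-1,3-dien-5-yn-1-yl}stannane | CC1=C(C#C/C(C)=C/C=C/[Sn](CCCC)(CCCC)CCCC)C(C)(C)C[C@H](O[Si](CC)(CC)CC)C1 | intermediate
15 | (E)-1,2-dichloroethene | Cl/C=C/Cl | starting material
16 | propyne | CC#C | starting material
17 | (E)-oct-4-ene-2,6-diyne | CC#C/C=C/C#CC | intermediate
18 | (2E,4E,6E)-octa-2,4,6-triene-2,7-diylbis[chlorobis(cyclopentadienyl)zirconium] | C/C([Zr](Cl)(C1C=CC=C1)C1C=CC=C1)=C\C=C\C=C(/C)[Zr](Cl)(C1C=CC=C1)C1C=CC=C1 | intermediate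
19 | (2E,4E,6E)-2,7-diiodoocta-2,4,6-triene | C/C(I)=C\C=C\C=C(/C)I | intermediate
20 | triethyl{[(1R)-4-[(3E,5E,7E,9E,11E)-12-iodo-3,7-dimethyltrideca-3,5,7,9,11-pentaen-1-yn-1-yl]-3,5,5-trimethylcyclohex-3-en-1-yl]oxy}silane | CC1=C(C#C/C(C)=C/C=C/C(C)=C/C=C/C=C(\C)I)C(C)(C)C[C@H](O[Si](CC)(CC)CC)C1 | intermediate
21 | methyl (4R)-2,6,6-trimethyl-4-(triethylsilyloxy)cyclohex-1-ene-1-carboxylate | CC1=C(C(=O)OC)C(C)(C)C[C@H](O[Si](CC)(CC)CC)C1 | intermediate
22 | [(4R)-2,6,6-trimethyl-4-(triethylsilyloxy)cyclohex-1-en-1-yl]methanol | CC1=C(CO)C(C)(C)C[C@H](O[Si](CC)(CC)CC)C1 | intermediate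
23 | [(1R,4S,6R)-2,2,6-trimethyl-4-(triethylsilyloxy)-7-oxabicyclo[4.1.0]heptan-1-yl]methanol | OC[C@@]12O[C@]1(C)C[C@@H](O[Si](CC)(CC)CC)CC2(C)C | intermediate
24 | (1S,4S,6R)-2,2,6-trimethyl-4-(triethylsilyloxy)-7-oxabicyclo[4.1.0]heptane-1-carbaldehyde | O=C[C@@]12O[C@]1(C)C[C@@H](O[Si](CC)(CC)CC)CC2(C)C | intermediate
25 | (1S,4S,6R)-1-ethenyl-2,2,6-trimethyl-4-(triethylsilyloxy)-7-oxabicyclo[4.1.0]heptane | C=C[C@@]12O[C@]1(C)C[C@@H](O[Si](CC)(CC)CC)CC2(C)C | intermediate
26 | 9-{2-[(1S,4S,6R)-2,2,6-trimethyl-4-(triethylsilyloxy)-7-oxabicyclo[4.1.0]heptan-1-yl]ethyl}-9-borabicyclo[3.3.1]nonane | B1(CC[C@@]34O[C@]3(C)C[C@@H](O[Si](CC)(CC)CC)CC4(C)C)C2CCCC1CCC2 | intermediate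
27 | 2-[(1S,4S,6R)-2,2,6-trimethyl-4-(triethylsilyloxy)-7-oxabicyclo[4.1.0]heptan-1-yl]ethan-1-ol | OCC[C@@]12O[C@]1(C)C[C@@H](O[Si](CC)(CC)CC)CC2(C)C | intermediate
28 | 2-[(1S,4S,6R)-2,2,6-trimethyl-4-(triethylsilyloxy)-7-oxabicyclo[4.1.0]heptan-1-yl]acetaldehyde | O=CC[C@@]12O[C@]1(C)C[C@@H](O[Si](CC)(CC)CC)CC2(C)C | intermediate
29 | 1,4-dichlorobut-2-yne | ClCC#CCCl | starting material
30 | sodium buta-1,3-diyn-1-ide | [Na+].[C-]#CC#C | intermediate
31 | penta-1,3-diyne | CC#CC#C | intermediate
32 | tributyl[(1E)-pent-1-en-3-yn-1-yl]stannane | CCCC[Sn](CCCC)(CCCC)/C=C/C#CC | intermediate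
33 | (3E,5E)-3-methyl-6-(tributylstannyl)-1-[(1S,4S,6R)-2,2,6-trimethyl-4-(triethylsilyloxy)-7-oxabicyclo[4.1.0]heptan-1-yl]hexa-3,5-dien-2-one | CCCC[Sn](CCCC)(CCCC)/C=C/C=C(\C)C(=O)C[C@@]12O[C@]1(C)C[C@@H](O[Si](CC)(CC)CC)CC2(C)C | intermediate
34 | 3,3'-bis-O-triethylsilyl halocynthiaxanthin (all-E) | CC1=C(C#C/C(C)=C/C=C/C(C)=C/C=C/C=C(C)/C=C/C=C(\C)C(=O)C[C@@]23O[C@]2(C)C[C@@H](O[Si](CC)(CC)CC)CC3(C)C)C(C)(C)C[C@H](O[Si](CC)(CC)CC)C1 | intermediate
35 | halocynthiaxanthin (all-E; ring A 3R; ring B 3'S,5'R,6'S) | CC1=C(C#C/C(C)=C/C=C/C(C)=C/C=C/C=C(C)/C=C/C=C(\C)C(=O)C[C@@]23O[C@]2(C)C[C@@H](O)CC3(C)C)C(C)(C)C[C@H](O)C1 | target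

## Step count and risks

Total step count: 23. Longest linear sequence: 15 (steps 1–5, 12–18, 21, 22, 23).

**Step 11 (mono-Stille coupling of the symmetric diiodide).** The risks are double coupling and the light sensitivity of iodide 20. The fallback sets out from 17 and 14 and comes back at 20. Enediyne 17 is treated with one equivalent of Cp2Zr(H)Cl and then I2, so the statistical event falls on the cheap enediyne; chromatography gives (2E,4E)-2-iodoocta-2,4-dien-6-yne F1. Stille coupling of F1 with 14 in a 1:1 ratio (Pd2(dba)3, AsPh3, NMP) gives triethyl{[(1R)-4-[(3E,5E,7E,9E)-3,7-dimethyltrideca-3,5,7,9-tetraene-1,11-diyn-1-yl]-3,5,5-trimethylcyclohex-3-en-1-yl]oxy}silane F2. Hydrozirconation of its unhindered methyl-capped alkyne with Cp2Zr(H)Cl, then I2, gives 20.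

**Step 21 (the proposed nickel hydroacylation).** The risks are aldehyde self-condensation, a stalled nickelacycle that does not undergo β-hydride elimination, and loss of the epoxide. The fallback uses known chemistry, sets out from 28 and 32 and comes back at 33. Nickel-catalysed reductive coupling (Ni(cod)2, tricyclopentylphosphine, Et3B, ethyl acetate, 25 °C) gives, with the same regiochemistry and syn addition, (3E,5E)-3-methyl-6-(tributylstannyl)-1-[(1S,4S,6R)-2,2,6-trimethyl-4-(triethylsilyloxy)-7-oxabicyclo[4.1.0]heptan-1-yl]hexa-3,5-dien-2-ol F3 as a mixture of carbinol epimers. Oxidation of this allylic alcohol with MnO2 in CH2Cl2 gives 33.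

**Step 22 (final Stille coupling).** The risks are slow transmetalation of the electron-poor dienone stannane and the fragility of the β,γ-epoxy ketone and polyenyl iodide. The fallback sets out from 20 together with 28 and 32 and comes back at 34. The ketone is carried at the alcohol level: the dienol stannane F3 (made as above from 28 and 32) is coupled with 20 under the same Stille conditions to give the bis-O-triethylsilyl 8'-hydroxy-7',8'-dihydro carotenoid F4. Its polyenylic secondary alcohol is then oxidised with MnO2 to give 34.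

## Further compounds

F1 | step 11 | (2E,4E)-2-iodoocta-2,4-dien-6-yne | C/C(I)=C\C=C\C#CC
F2 | step 11 | triethyl{[(1R)-4-[(3E,5E,7E,9E)-3,7-dimethyltrideca-3,5,7,9-tetraene-1,11-diyn-1-yl]-3,5,5-trimethylcyclohex-3-en-1-yl]oxy}silane | CC1=C(C#C/C(C)=C/C=C/C(C)=C/C=C/C#CC)C(C)(C)C[C@H](O[Si](CC)(CC)CC)C1
F3 | step 21 | (3E,5E)-3-methyl-6-(tributylstannyl)-1-[(1S,4S,6R)-2,2,6-trimethyl-4-(triethylsilyloxy)-7-oxabicyclo[4.1.0]heptan-1-yl]hexa-3,5-dien-2-ol (both carbinol epimers) | CCCC[Sn](CCCC)(CCCC)/C=C/C=C(\C)C(O)C[C@@]12O[C@]1(C)C[C@@H](O[Si](CC)(CC)CC)CC2(C)C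
F4 | step 22 | 3,3'-bis-O-triethylsilyl 8'-hydroxy-7',8'-dihydro precursor of 34 (both C8' epimers) | CC1=C(C#C/C(C)=C/C=C/C(C)=C/C=C/C=C(C)/C=C/C=C(\C)C(O)C[C@@]23O[C@]2(C)C[C@@H](O[Si](CC)(CC)CC)CC3(C)C)C(C)(C)C[C@H](O[Si](CC)(CC)CC)C1
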